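Partner goes two ways.

common to all: substrate 0.030 M; free catalyst 0.20 mM
- winter: partner 0.030 M; temperature 35 °C; the very flask that is asked about, followed so far
- autumn: partner 0.030 M; temperature 41 °C; run made earlier
- flask: partner 0.0300 M; temperature 35 °C; time 30 min

| run | time / min | product / % |
|---|---|---|
| winter | 2.00 | 10.8 |
| winter | 4.00 | 17.2 |
| winter | 10.0 | 23.5 |
| winter | 25.0 | 26.7 |
| autumn | 2.00 | 15.9 |
| autumn | 4.00 | 20.7 |
| autumn | 10.0 | 25.9 |
| autumn | 25.0 | 27.3 |

(readings scatter by 1 percentage point)

- south: at 30 min raise the temperature by 20 K, then wait 30 min
- north-west: at 30 min add free catalyst, 100 % of the amount charged, then wait 30 min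
- south-west: at 30 min add partner, 50.0 % of the amount charged, then wait 30 min
- south-east: at 30 min take out 90 % of the product then present, then wait 30 min
- west: change nothing and wait 30 min more

- product that was removed still counts
- what may be going on: substrate + free catalyst <-> free catalyst + open intermediate; free catalyst + open intermediate <-> catalyst intermediate; partner + catalyst intermediate -> free catalyst + product; 2 partner -> homo dimer
- additions bring no volume worth counting

- product, in percent of the substrate first charged, at 30 min
- the remedy with the largest gain of product, or "none" below 2 percentage points (south / north-west / south-west / south-east / west / none)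
- product present, with what was taken out counted in, in percent of the substrate first charged, after south
- product present, with what was taken out counted in, in percent of the substrate first charged, after south-west

The winter and autumn runs end close together, at 26.7 % and 27.3 %, with a mean level of 27.0 %. The warmer autumn run is ahead at 2.00 min, with 15.9 % against 10.8 %, so warming moves the early readings and leaves the level about where it was.

My reckoning takes c(partner) as falling by coupling, first order, and by dimerisation, second order. A share a of the partner charge then yields ln(1 + N·a)/N of that charge as product. Partner and substrate are charged equally, so the level gives N = 8.23, the rate of partner's loss to homo dimer over its rate of loss to product at the full charge, a selectivity factor. Partner is thus the limiting reagent.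

One number is enough only if one coupling constant fits the whole winter run. With N, the reading at 2.00 min gives 0.0956 min⁻¹ as an average from the start, and the reading at 10.0 min gives 0.127 min⁻¹. Both carry the scatter of the readings, but they suggest a slow start, so one number is not enough. Later partner meets a smaller N, about 6.20.

At 30 min the reckoning leaves 0.246 % of the partner charge, against the 2 percentage points that counts. Product therefore stays near 27.0 %, and south, north-west, south-east and west gain too little to count. South-west adds half a charge of partner, which gains 23 points and brings product to 50.0 %.

The forecast, resting on “partner being lost to second-order dimerisation, which outruns coupling”, says 27.2 %, south-west, 27.8 % after south and 46 % after south-west.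

The flask gives 28.3 %, south-west, 28.3 % after south and 52.1 % after south-west.

    substrate + free catalyst ⇌ free catalyst + open intermediate (K = 1.40, k = 42.0 L mol⁻¹ s⁻¹, Ea = 51.0 kJ mol⁻¹, ΔH = −60.0 kJ mol⁻¹)
    free catalyst + open intermediate ⇌ catalyst intermediate (K = 13.0 L mol⁻¹, k = 150 L mol⁻¹ s⁻¹, Ea = 44.0 kJ mol⁻¹, ΔH = 18.0 kJ mol⁻¹)
    partner + catalyst intermediate → free catalyst + product (k = 140 L mol⁻¹ s⁻¹, Ea = 35.0 kJ mol⁻¹)
    2 partner → homo dimer (k = 0.290 L mol⁻¹ s⁻¹, Ea = 44.0 kJ mol⁻¹)
    (constants at 35 °C)

South-west gains 24 points in this flask, against the 23 points reckoned with the later N. When the partner went in at 30.0 min, this flask held 14.0 % of its catalyst as catalyst intermediate. For the neighbour flask with 0.018 M of partner, the starting N gives 21.7 % and the later N gives 25.0 %. That neighbour flask holds 23.8 % of product at 30.0 min, above the first and below the second.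

The readings are simulated for an exercise; noise was put on by code.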